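The ten-membered ring is released, not closed: the target is led back to a cis-fused bicycle in which C1 is bonded to C6 and C10 carries a spiro-epoxide (C14). The feature exploited is the 1,3-disposition about C1 of oxygen-bearing C6 and C10 (the alkene carbon that carries C14–OH), together with the ring-cis C4=C5 alkene, which can be housed in the cyclohexene ring B of that bicycle. In one operation, Grob fragmentation of the tertiary C6 titanium alkoxide cuts C1–C6 and delivers the C6 ketone, the C1=C10 alkene of defined geometry and the free C14 alcohol. The precursor already carries C7 and C8 in their final configuration, with O6, C11 and O8 cis on ring A.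

Key step: step 19

Remark: germacrane numbering (C1 to C15) is used for all intermediates, ring A is C6–C7–C8–C9–C10–C1 and ring B is C1–C2–C3–C4–C5–C6; chloride 15 is taken on as a mixture of alkene isomers because both give the same allylchromium species in step 13.

Step 1
Reactants: 1 3-ethoxycyclohex-2-en-1-one
Product: 4 3-(hydroxymethyl)cyclohex-2-en-1-one, via alkoxide adduct 2 (not isolated), via MOM ether enone 3 (not isolated)
Conditions: Bu3SnCH2OCH2OMe, n-BuLi, THF, −78 °C; then 1; then 3 M HCl, MeOH, 50 °C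
Reagents that add atoms: tributyl[(methoxymethoxy)methyl]stannane, CCCC[Sn](CCCC)(CCCC)COCOC; water, O
Why: Tin–lithium exchange gives an α-alkoxymethyllithium that adds 1,2 to the vinylogous ester, and aqueous acid then effects the Stork–Danheiser transposition to the 3-substituted enone and cleaves the MOM acetal; no stereocentre is formed.

Step 2
Reactants: 4 3-(hydroxymethyl)cyclohex-2-en-1-one
Product: 5 3-{[(tert-butyldiphenylsilyl)oxy]methyl}cyclohex-2-en-1-one
Conditions: TBDPSCl, imidazole, CH2Cl2, 0 °C to rt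
Reagents that add atoms: tert-butyl(chloro)diphenylsilane, CC(C)(C)[Si](Cl)(c1ccccc1)c1ccccc1
Why: Silylation of a primary allylic alcohol gives the robust C15 silyl ether that has to last until the final step.

Step 3
Reactants: 5 TBDPS-protected enone
Product: 6 1-{[(tert-butyldiphenylsilyl)oxy]methyl}-3-[(trimethylsilyl)oxy]cyclohexa-1,3-diene
Conditions: LiN(iPr)2, THF, −78 °C; then Me3SiCl
Reagents that add atoms: chlorotrimethylsilane, C[Si](C)(C)Cl
Why: Kinetic deprotonation of a 3-substituted cyclohexenone takes place at the saturated α' carbon (C1), and O-silylation of the cross-conjugated enolate gives the 2-silyloxydiene needed for a Mukaiyama aldol at C1.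

Step 4
Reactants: 7 (2R)-butane-1,2,4-triol
Product: 8 [(2R,4R)-2-(4-methoxyphenyl)-1,3-dioxan-4-yl]methanol
Conditions: 4-MeOC6H4CH(OMe)2, CSA (cat.), CH2Cl2, rt
Reagents that add atoms: 4-methoxybenzaldehyde dimethyl acetal, COc1ccc(cc1)C(OC)OC
Why: Acid-catalysed transacetalisation under equilibrium control gives the six-membered 2,4-O-acetal with aryl and CH2OH both equatorial, which leaves the C7 hydroxyl free; the C8 stereocentre comes from the triol and the acetal carbon is set thermodynamically.

Step 5
Reactants: 8 dioxanyl methanol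
Product: 9 (2R,4R)-2-(4-methoxyphenyl)-1,3-dioxane-4-carbaldehyde
Conditions: DMP, NaHCO3, CH2Cl2, 0 °C to rt
Reagents that add atoms: none
Why: Buffered Dess–Martin oxidation gives the α-alkoxy aldehyde without epimerising C8, which is held in the acetal ring.

Step 6
Reactants: 10 2-bromoprop-2-en-1-ol
Product: 11 [(2-bromoprop-2-en-1-yl)oxy](tert-butyl)dimethylsilane
Conditions: TBSCl, imidazole, CH2Cl2, 0 °C
Reagents that add atoms: tert-butyl(chloro)dimethylsilane, CC(C)(C)[Si](C)(C)Cl
Why: Standard silylation gives the C11–C13 unit with the future C12 oxygen as a TBS ether, which can later be removed in the presence of the TBDPS ethers.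

Step 7
Reactants: 9 dioxane carbaldehyde; 11 bromoallyl silyl ether
Product: 13 2-{[(tert-butyldimethylsilyl)oxy]methyl}-1-[(2R,4R)-2-(4-methoxyphenyl)-1,3-dioxan-4-yl]prop-2-en-1-ol (both C7 epimers), via alkenylchromium reagent 12 (not isolated)
Conditions: CrCl2, NiCl2 (cat.), DMF, rt
Reagents that add atoms: none
Why: Nozaki–Hiyama–Kishi alkenylation, in which the nickel-catalysed alkenylchromium adds chemoselectively to the α-alkoxy aldehyde without silyl migration; the new C7 carbinol forms as an epimer mixture, which does not matter because C7 becomes planar in step 8.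

Step 8
Reactants: 13 allylic alcohol
Product: 15 tert-butyl({2-(chloromethyl)-3-[(2R,4R)-2-(4-methoxyphenyl)-1,3-dioxan-4-yl]prop-2-en-1-yl}oxy)dimethylsilane (alkene isomer mixture), via allylic mesylate 14 (not isolated)
Conditions: MsCl, 2,4,6-collidine, LiCl, DMF, 0 °C to rt
Reagents that add atoms: lithium chloride, [Li+].[Cl-]
Why: The mesylate is displaced by chloride with allylic transposition (SN2'), and chloride-mediated equilibration favours the trisubstituted alkene with the primary chloride; the C7 stereocentre disappears and the neutral conditions spare the acetal and the silyl ether.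

Step 9
Reactants: 15 allylic chloride acetal
Product: 16 (3R)-6-chloro-5-{[(tert-butyldimethylsilyl)oxy]methyl}-3-[(4-methoxybenzyl)oxy]hex-4-en-1-ol
Conditions: iBu2AlH, CH2Cl2, −78 to 0 °C
Reagents that add atoms: none
Why: Reductive opening of the 4-methoxybenzylidene acetal, in which aluminium binds the less hindered primary oxygen (O10) and hydride reduces the oxocarbenium ion, so the PMB ether ends on the secondary C8 oxygen and C10 is freed; C8 is untouched.

Step 10
Reactants: 16 primary alcohol
Product: 17 (3R)-6-chloro-5-{[(tert-butyldimethylsilyl)oxy]methyl}-3-[(4-methoxybenzyl)oxy]hex-4-enal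
Conditions: DMP, NaHCO3, CH2Cl2, 0 °C
Reagents that add atoms: none
Why: Buffered Dess–Martin oxidation gives the β-alkoxy aldehyde under non-basic conditions that avoid β-elimination of the PMB ether.

Step 11
Reactants: 6 silyloxydiene; 17 C7–C10 aldehyde
Product: 18 (6R)-6-[(1R,3R)-6-chloro-5-{[(tert-butyldimethylsilyl)oxy]methyl}-1-hydroxy-3-[(4-methoxybenzyl)oxy]hex-4-en-1-yl]-3-{[(tert-butyldiphenylsilyl)oxy]methyl}cyclohex-2-en-1-one
Conditions: BF3·OEt2, CH2Cl2, −78 °C
Reagents that add atoms: none
Why: Mukaiyama aldol through an open transition state, in which the BF3-bound β-alkoxy aldehyde is attacked anti to the C8–O dipole (1,3-anti, C10 relative to C8) and the ring-locked enol silane reacts through its antiperiplanar arrangement (C1/C10 anti); minor diastereomers would be removed by chromatography.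

Step 12
Reactants: 18 aldol adduct
Product: 19 C10 trimethylsilyl ether of 18
Conditions: Me3SiCl, imidazole, CH2Cl2, 0 °C
Reagents that add atoms: chlorotrimethylsilane, C[Si](C)(C)Cl
Why: Mild silylation caps the β-hydroxy ketone without elimination; the C10 silyl ether stops the hydroxyl from binding chromium in step 13 and acts as an equatorial anchor for the ring A chair.

Step 13
Reactants: 19 silylated aldol adduct
Product: 21 cis-fused bicyclic tertiary alcohol (C6–OH and C1–H syn; C6–OH, the C7 side chain and C8–OPMB on one face of ring A, C10–OSiMe3 on the other), via allylchromium species 20 (not isolated)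
Conditions: CrCl2, LiI (cat.), THF, rt
Reagents that add atoms: none
Why: Intramolecular Nozaki–Hiyama allylation, in which the equilibrating allylchromium adds through C7 to the C6 ketone in a closed six-membered chair transition state fused to the forming ring A; the equatorial C10 silyl ether, which is anti to C8–O, forces the C8 ether axial and into the allyl plane, where it can coordinate chromium, so C11 takes the equatorial site and C6 and C7 should form with O6, C11 and O8 all cis and with a cis ring fusion.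

Step 14
Reactants: 21 bicyclic tertiary alcohol
Product: 22 bis(trimethylsilyl) ether (O6 and O10)
Conditions: Me3SiOTf, 2,6-lutidine, CH2Cl2, −78 °C
Reagents that add atoms: trimethylsilyl trifluoromethanesulfonate, C[Si](C)(C)OS(=O)(=O)C(F)(F)F
Why: The silyl triflate caps the hindered tertiary C6 alcohol, so that no C6 alkoxide can form, and no retro-aldol or premature fragmentation can occur, while C10 is at the ketone and epoxide stage.

Step 15
Reactants: 22 bis-silyl ether
Product: 23 C10 alcohol with O6 still silylated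
Conditions: K2CO3, MeOH, 0 °C
Reagents that add atoms: none
Why: Methanolysis removes the secondary trimethylsilyl ether much faster than the hindered tertiary one and leaves the TBS, TBDPS and PMB ethers untouched.

Step 16
Reactants: 23 C10 alcohol
Product: 24 C10 ketone (O6–SiMe3)
Conditions: DMP, NaHCO3, CH2Cl2, 0 °C
Reagents that add atoms: none
Why: Neutral Dess–Martin oxidation gives the ketone without epimerising C1; with O6 silylated, a trans-fused C1 epimer would need the two bulky ethers at O6 and O8 syn-diaxial, so the cis fusion is also the stable one.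

Step 17
Reactants: 24 C10 ketone
Product: 25 spiro-epoxide (C14 on the face of O6 and H1, epoxide oxygen on the face of C2; O6–SiMe3)
Conditions: [Me3S]I, n-BuLi, THF, −10 to 0 °C
Reagents that add atoms: trimethylsulfonium iodide, C[S+](C)C.[I-]
Why: Corey–Chaykovsky epoxidation, in which dimethylsulfonium methylide adds irreversibly to the C10 carbonyl on the face away from the axial C5 of ring B (the face of O6), and the resulting alkoxide closes the oxirane, so C14 ends cis to O6 and the oxygen cis to C2.

Step 18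
Reactants: 25 silylated epoxide
Product: 26 cis-fused epoxy alcohol, (1S,6R,7R,8R,10R) in germacrane numbering (C1–C6 bond, C10 spiro-oxirane, free tertiary C6–OH)
Conditions: Bu4NF, AcOH, THF, 0 °C
Reagents that add atoms: none
Why: Buffered fluoride removes the trimethylsilyl group much faster than the primary TBS and TBDPS groups, and the acetic acid buffer keeps the liberated C6 oxygen protonated, so the epoxide is not attacked.

Step 19
Reactants: 26 cis-fused epoxy alcohol
Product: 27 ten-membered dienone, (7R,8R), with C6 ketone, ring-cis C1=C10 and C4=C5 alkenes and free C14–OH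
Conditions: Ti(OiPr)4 (2 equiv), toluene, 25 to 60 °C
Reagents that add atoms: none
Why: Ligand exchange gives the C6 titanium alkoxide, whose oxygen pushes into the C1–C6 bond while a second titanium centre activates the oxirane, so that C1–C6 and the tertiary C10–O bond break in concert and the C6 carbonyl, the C1=C10 π bond and the C14 alkoxide appear; the closest known reaction type is the titanium-promoted Grob fragmentation of 3,4-epoxy alcohols to medium-ring ketones. The step forms no ring-closing bond: the carbocycle C1–C10 is set free when the ring-fusion bond of the bicycle is severed. No stereocentre is created; C7 and C8 are carried through unchanged and C1, C6 and C10 are erased. The selectivity needed is fragmentation over attack of the C6 oxygen on C14 (5-exo opening to a bridged ether), and it should be secured by the non-basic, Lewis-acidic medium, which polarises the tertiary C10–O bond, and by the chair in which O6 and O8 are both axial and can be bridged by titanium. That same chair holds the equatorial C10–O bond antiperiplanar to C1–C6 with C2 axial on ring A and synclinal to C9, which translates into the ring-cis C1=C10 alkene only; the C4=C5 geometry is fixed by its origin in ring B.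

Step 20
Reactants: 27 ten-membered dienone
Product: 28 C14 tert-butyldiphenylsilyl ether of 27
Conditions: TBDPSCl, imidazole, CH2Cl2, 0 °C
Reagents that add atoms: tert-butyl(chloro)diphenylsilane, CC(C)(C)[Si](Cl)(c1ccccc1)c1ccccc1
Why: Silylation of the primary allylic alcohol under mild conditions, which do not enolise the β-alkoxy ketone, gives C14 the same robust protection as C15.

Step 21
Reactants: 28 protected dienone
Product: 29 (6R)-allylic alcohol (H6 anti to H7)
Conditions: 2-methyl-CBS-oxazaborolidine (0.3 equiv) of the handedness that delivers 29, catecholborane, toluene, −78 to −40 °C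
Reagents that add atoms: none
Why: Corey–Bakshi–Shibata reduction, in which the catalyst binds the carbonyl oxygen anti to the branched C7 flank (taken as the larger one) and delivers hydride to the face that gives the (6R) alcohol; catecholborane at low temperature reduces the enone 1,2 and leaves the other alkenes alone.

Step 22
Reactants: 29 allylic alcohol
Product: 30 C6,C12-diol
Conditions: PPTS, MeOH, 0 °C to rt
Reagents that add atoms: none
Why: Mild acidic methanolysis cleaves the primary allylic TBS ether far faster than the two TBDPS ethers and does not affect the PMB ether.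

Step 23
Reactants: 30 C6,C12-diol
Product: 33 trans-fused α-methylene-γ-butyrolactone (6,12-olide), via hydroxy enal 31 (not isolated), via lactol 32 (not isolated)
Conditions: TEMPO (cat.), PhI(OAc)2, CH2Cl2, rt
Reagents that add atoms: none
Why: Oxidative lactonisation of a 1,4-diol, in which the oxoammonium oxidant takes the primary allylic C12 alcohol to the enal, the C6 hydroxyl traps it as a lactol and a second oxidation gives the lactone; C6 and C7 are untouched, so the fusion stays trans.

Step 24
Reactants: 33 lactone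
Product: 34 C8 alcohol
Conditions: DDQ, CH2Cl2, pH 7 buffer, 0 °C
Reagents that add atoms: none
Why: Oxidative cleavage of the PMB ether frees O8 only now, after O6 has been used for the lactone, so the two secondary oxygens are never in competition.

Step 25
Reactants: 34 C8 alcohol; 35 angelic acid
Product: 37 C8 angelate with C14 and C15 still silylated, via angelic trichlorobenzoic anhydride 36 (not isolated)
Conditions: 2,4,6-Cl3C6H2COCl, Et3N, toluene, rt; then 34, toluene, 75 °C
Reagents that add atoms: none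
Why: Yamaguchi-type acylation through the mixed anhydride, run without a nucleophilic amine catalyst so that the (Z)-2-methylbut-2-enoyl group is transferred without isomerisation to the tiglate; the configuration at C8 is retained.

Step 26
Reactants: 37 bis-silylated angelate
Product: 38 target compound, (6R,7R,8R)
Conditions: HF·pyridine, pyridine, THF, 0 °C to rt
Reagents that add atoms: none
Why: Buffered fluoride cleaves both primary allylic silyl ethers under conditions that the α-methylene lactone and the angelate tolerate.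

Compound list
1 | 3-ethoxycyclohex-2-en-1-one | CCOC1=CC(=O)CCC1 | starting material
2 | 3-ethoxy-1-[(methoxymethoxy)methyl]cyclohex-2-en-1-ol, present as its lithium alkoxide | CCOC1=CC(O)(COCOC)CCC1 | intermediate
3 | 3-[(methoxymethoxy)methyl]cyclohex-2-en-1-one | O=C1C=C(COCOC)CCC1 | intermediate
4 | 3-(hydroxymethyl)cyclohex-2-en-1-one | O=C1C=C(CO)CCC1 | intermediate
5 | 3-{[(tert-butyldiphenylsilyl)oxy]methyl}cyclohex-2-en-1-one | O=C1C=C(CO[Si](c2ccccc2)(c2ccccc2)C(C)(C)C)CCC1 | intermediate
6 | 1-{[(tert-butyldiphenylsilyl)oxy]methyl}-3-[(trimethylsilyl)oxy]cyclohexa-1,3-diene | C[Si](C)(C)OC1=CCCC(CO[Si](c2ccccc2)(c2ccccc2)C(C)(C)C)=C1 | intermediate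
7 | (2R)-butane-1,2,4-triol | OC[C@H](O)CCO | starting material
8 | [(2R,4R)-2-(4-methoxyphenyl)-1,3-dioxan-4-yl]methanol | OC[C@H]1CCO[C@@H](c2ccc(OC)cc2)O1 | intermediate
9 | (2R,4R)-2-(4-methoxyphenyl)-1,3-dioxane-4-carbaldehyde | O=C[C@H]1CCO[C@@H](c2ccc(OC)cc2)O1 | intermediate
10 | 2-bromoprop-2-en-1-ol | OCC(Br)=C | starting material
11 | [(2-bromoprop-2-en-1-yl)oxy](tert-butyl)dimethylsilane | C=C(Br)CO[Si](C)(C)C(C)(C)C | intermediate
12 | {3-[(tert-butyldimethylsilyl)oxy]prop-1-en-2-yl}chromium dichloride (trivalent chromium, solvated) | C=C([Cr](Cl)Cl)CO[Si](C)(C)C(C)(C)C | intermediate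
13 | 2-{[(tert-butyldimethylsilyl)oxy]methyl}-1-[(2R,4R)-2-(4-methoxyphenyl)-1,3-dioxan-4-yl]prop-2-en-1-ol, both C7 epimers | C=C(CO[Si](C)(C)C(C)(C)C)C(O)[C@H]1CCO[C@@H](c2ccc(OC)cc2)O1 | intermediate
14 | methanesulfonate of 13 | C=C(CO[Si](C)(C)C(C)(C)C)C(OS(C)(=O)=O)[C@H]1CCO[C@@H](c2ccc(OC)cc2)O1 | intermediate
15 | tert-butyl({2-(chloromethyl)-3-[(2R,4R)-2-(4-methoxyphenyl)-1,3-dioxan-4-yl]prop-2-en-1-yl}oxy)dimethylsilane, alkene isomer mixture | ClCC(CO[Si](C)(C)C(C)(C)C)=C[C@H]1CCO[C@@H](c2ccc(OC)cc2)O1 | intermediate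
16 | (3R)-6-chloro-5-{[(tert-butyldimethylsilyl)oxy]methyl}-3-[(4-methoxybenzyl)oxy]hex-4-en-1-ol, alkene isomer mixture | ClCC(CO[Si](C)(C)C(C)(C)C)=C[C@H](OCc1ccc(OC)cc1)CCO | intermediate
17 | (3R)-6-chloro-5-{[(tert-butyldimethylsilyl)oxy]methyl}-3-[(4-methoxybenzyl)oxy]hex-4-enal, alkene isomer mixture | ClCC(CO[Si](C)(C)C(C)(C)C)=C[C@H](OCc1ccc(OC)cc1)CC=O | intermediate
18 | (6R)-6-[(1R,3R)-6-chloro-5-{[(tert-butyldimethylsilyl)oxy]methyl}-1-hydroxy-3-[(4-methoxybenzyl)oxy]hex-4-en-1-yl]-3-{[(tert-butyldiphenylsilyl)oxy]methyl}cyclohex-2-en-1-one (C1/C10 anti, C8/C10 anti) | ClCC(CO[Si](C)(C)C(C)(C)C)=C[C@H](OCc1ccc(OC)cc1)C[C@@H](O)[C@H]2CCC(CO[Si](c3ccccc3)(c3ccccc3)C(C)(C)C)=CC2=O | intermediate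
19 | C10 trimethylsilyl ether of 18 | ClCC(CO[Si](C)(C)C(C)(C)C)=C[C@H](OCc1ccc(OC)cc1)C[C@@H](O[Si](C)(C)C)[C@H]2CCC(CO[Si](c3ccccc3)(c3ccccc3)C(C)(C)C)=CC2=O | intermediate
20 | allylchromium dichloride derived from 19 (trivalent chromium, shown as the primary σ-allyl form) | Cl[Cr](Cl)CC(CO[Si](C)(C)C(C)(C)C)=C[C@H](OCc1ccc(OC)cc1)C[C@@H](O[Si](C)(C)C)[C@H]2CCC(CO[Si](c3ccccc3)(c3ccccc3)C(C)(C)C)=CC2=O | intermediate
21 | cis-fused bicyclic tertiary alcohol: octahydronaphthalene with C6–OH at the ring fusion, C7 3-(TBS-oxy)prop-1-en-2-yl, C8–OPMB, C10–OSiMe3, C4 CH2OTBDPS; O6, C11, O8 and H1 on one face, O10 on the other | O[C@]12[C@H](C(=C)CO[Si](C)(C)C(C)(C)C)[C@H](OCc3ccc(OC)cc3)C[C@@H](O[Si](C)(C)C)[C@H]1CCC(CO[Si](c4ccccc4)(c4ccccc4)C(C)(C)C)=C2 | intermediate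
22 | O6,O10-bis(trimethylsilyl) ether of the bicycle | C[Si](C)(C)O[C@]12[C@H](C(=C)CO[Si](C)(C)C(C)(C)C)[C@H](OCc3ccc(OC)cc3)C[C@@H](O[Si](C)(C)C)[C@H]1CCC(CO[Si](c4ccccc4)(c4ccccc4)C(C)(C)C)=C2 | intermediate
23 | C10 alcohol, O6 trimethylsilyl ether | C[Si](C)(C)O[C@]12[C@H](C(=C)CO[Si](C)(C)C(C)(C)C)[C@H](OCc3ccc(OC)cc3)C[C@@H](O)[C@H]1CCC(CO[Si](c4ccccc4)(c4ccccc4)C(C)(C)C)=C2 | intermediate
24 | C10 ketone, O6 trimethylsilyl ether | C[Si](C)(C)O[C@]12[C@H](C(=C)CO[Si](C)(C)C(C)(C)C)[C@H](OCc3ccc(OC)cc3)CC(=O)[C@H]1CCC(CO[Si](c4ccccc4)(c4ccccc4)C(C)(C)C)=C2 | intermediate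
25 | C10 spiro-epoxide, O6 trimethylsilyl ether (C14 cis to O6, epoxide oxygen cis to C2) | C[Si](C)(C)O[C@]12[C@H](C(=C)CO[Si](C)(C)C(C)(C)C)[C@H](OCc3ccc(OC)cc3)C[C@]4(CO4)[C@H]1CCC(CO[Si](c5ccccc5)(c5ccccc5)C(C)(C)C)=C2 | intermediate
26 | cis-fused bicyclic epoxy alcohol, (1S,6R,7R,8R,10R) in germacrane numbering: C1–C6 bonded, C10 spiro-oxirane, tertiary C6–OH, C8–OPMB, C12–OTBS, C15–OTBDPS | O[C@]12[C@H](C(=C)CO[Si](C)(C)C(C)(C)C)[C@H](OCc3ccc(OC)cc3)C[C@]4(CO4)[C@H]1CCC(CO[Si](c5ccccc5)(c5ccccc5)C(C)(C)C)=C2 | intermediate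
27 | ten-membered dienone, (7R,8R): C6 ketone, ring-cis C1=C10 and C4=C5, free C14–OH, C8–OPMB, C12–OTBS, C15–OTBDPS | O=C1/C=C(/CO[Si](c2ccccc2)(c2ccccc2)C(C)(C)C)CC/C=C(/CO)C[C@@H](OCc2ccc(OC)cc2)[C@H]1C(=C)CO[Si](C)(C)C(C)(C)C | intermediate
28 | C14 tert-butyldiphenylsilyl ether of 27 | O=C1/C=C(/CO[Si](c2ccccc2)(c2ccccc2)C(C)(C)C)CC/C=C(/CO[Si](c2ccccc2)(c2ccccc2)C(C)(C)C)C[C@@H](OCc2ccc(OC)cc2)[C@H]1C(=C)CO[Si](C)(C)C(C)(C)C | intermediate
29 | (6R)-alcohol from 28 | O[C@@H]1/C=C(/CO[Si](c2ccccc2)(c2ccccc2)C(C)(C)C)CC/C=C(/CO[Si](c2ccccc2)(c2ccccc2)C(C)(C)C)C[C@@H](OCc2ccc(OC)cc2)[C@H]1C(=C)CO[Si](C)(C)C(C)(C)C | intermediate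
30 | C6,C12-diol | O[C@@H]1/C=C(/CO[Si](c2ccccc2)(c2ccccc2)C(C)(C)C)CC/C=C(/CO[Si](c2ccccc2)(c2ccccc2)C(C)(C)C)C[C@@H](OCc2ccc(OC)cc2)[C@H]1C(=C)CO | intermediate
31 | C12 enal with free C6–OH | O[C@@H]1/C=C(/CO[Si](c2ccccc2)(c2ccccc2)C(C)(C)C)CC/C=C(/CO[Si](c2ccccc2)(c2ccccc2)C(C)(C)C)C[C@@H](OCc2ccc(OC)cc2)[C@H]1C(=C)C=O | intermediate
32 | C12 lactol (either configuration at C12) | C=C1C(O)O[C@@H]2/C=C(/CO[Si](c3ccccc3)(c3ccccc3)C(C)(C)C)CC/C=C(/CO[Si](c3ccccc3)(c3ccccc3)C(C)(C)C)C[C@@H](OCc3ccc(OC)cc3)[C@@H]12 | intermediate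
33 | trans-fused 6,12-olide with C8–OPMB and C14, C15 TBDPS ethers | C=C1C(=O)O[C@@H]2/C=C(/CO[Si](c3ccccc3)(c3ccccc3)C(C)(C)C)CC/C=C(/CO[Si](c3ccccc3)(c3ccccc3)C(C)(C)C)C[C@@H](OCc3ccc(OC)cc3)[C@@H]12 | intermediate
34 | C8 alcohol of the lactone | C=C1C(=O)O[C@@H]2/C=C(/CO[Si](c3ccccc3)(c3ccccc3)C(C)(C)C)CC/C=C(/CO[Si](c3ccccc3)(c3ccccc3)C(C)(C)C)C[C@@H](O)[C@@H]12 | intermediate
35 | angelic acid, (2Z)-2-methylbut-2-enoic acid | C/C=C(/C)C(=O)O | starting material
36 | angelic 2,4,6-trichlorobenzoic anhydride | C/C=C(/C)C(=O)OC(=O)c1c(Cl)cc(Cl)cc1Cl | intermediate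
37 | C8 angelate with C14 and C15 TBDPS ethers | C=C1C(=O)O[C@@H]2/C=C(/CO[Si](c3ccccc3)(c3ccccc3)C(C)(C)C)CC/C=C(/CO[Si](c3ccccc3)(c3ccccc3)C(C)(C)C)C[C@@H](OC(=O)/C(C)=C\C)[C@@H]12 | intermediate
38 | CNP0182172.4, (6R,7R,8R)-8-angeloyloxy-14,15-dihydroxygermacra-1(10),4,11(13)-trien-6,12-olide with ring-cis C1=C10 and C4=C5 | C=C1C(=O)O[C@@H]2/C=C(/CO)CC/C=C(/CO)C[C@@H](OC(=O)/C(C)=C\C)[C@@H]12 | target

Total step count: 26. Longest linear sequence: 22 steps (from 7 through steps 4, 5 and 7 to 26).

Steps most likely to fail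

Step 13 (ring A closure). Ring A may close through the alternative chair, in which the C8 ether is equatorial and out of the allyl plane; this would place C11 trans to O8 (wrong facial selectivity at C7). The allylchromium may also lose the C8 alkoxide by 1,4-elimination. The fallback sets out from 19 and comes back at 21. The PMB group is removed first (DDQ, CH2Cl2, pH 7 buffer, 0 °C) to give the free C8 alcohol F1. Ring A is then closed by a Barbier allylation with indium powder and NaI in DMF at rt, in which the C8 hydroxyl binds the allylindium as an internal ligand and is thereby held in the allyl plane (hydroxyl-directed, chelation-controlled allylation); this should give the C6,C8-diol F2. Selective etherification of the secondary C8 hydroxyl (NaH, 4-methoxybenzyl bromide, Bu4NI, THF, 0 °C) returns to 21.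

Step 19 (key fragmentation). The C6 oxygen may attack C14 of the oxirane (5-exo opening to a bridged ether) faster than the C1–C6 bond breaks, or the chair with O6 and O8 axial may not be populated enough. The fallback sets out from 25 and comes back at 27. The fragmentation is triggered from the epoxide side on the silyl ether itself: catalytic Me3SiOTf with 2,6-di-tert-butyl-4-methylpyridine in CH2Cl2 at −78 °C silylates the oxirane oxygen, the tertiary C10–O bond ionises and the C6 silyl ether oxygen supplies the push, so the C6 oxygen is never a free nucleophile. This should give the C14 trimethylsilyl ether F3, and K2CO3 in MeOH at 0 °C then returns to 27.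

Step 21 (C6 reduction). Facial selectivity at C6 may be poor, because the two flanks of the ketone (branched C7 and the cis-enone carbon C5) may not differ enough for the catalyst. The fallback sets out from 28 and comes back at 29. A substrate-controlled Luche reduction (NaBH4, CeCl3·7H2O, MeOH, −78 °C) is used instead; should it deliver the C6-epimeric alcohol F4, a Mitsunobu inversion (4-nitrobenzoic acid, PPh3, diisopropyl azodicarboxylate, toluene, 0 °C) gives the inverted 4-nitrobenzoate F5, and methanolysis (K2CO3, MeOH, 0 °C) returns to 29.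

Further compounds
F1 | step 13 | C8 alcohol from 19 (PMB removed, allylic chloride and C10–OSiMe3 kept) | ClCC(CO[Si](C)(C)C(C)(C)C)=C[C@H](O)C[C@@H](O[Si](C)(C)C)[C@H]2CCC(CO[Si](c3ccccc3)(c3ccccc3)C(C)(C)C)=CC2=O
F2 | step 13 | cis-fused bicyclic C6,C8-diol (as 21 with free C8–OH) | O[C@]12[C@H](C(=C)CO[Si](C)(C)C(C)(C)C)[C@H](O)C[C@@H](O[Si](C)(C)C)[C@H]1CCC(CO[Si](c3ccccc3)(c3ccccc3)C(C)(C)C)=C2
F3 | step 19 | C14 trimethylsilyl ether of 27 | O=C1/C=C(/CO[Si](c2ccccc2)(c2ccccc2)C(C)(C)C)CC/C=C(/CO[Si](C)(C)C)C[C@@H](OCc2ccc(OC)cc2)[C@H]1C(=C)CO[Si](C)(C)C(C)(C)C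
F4 | step 21 | C6 epimer of 29, (6S)-alcohol | O[C@H]1/C=C(/CO[Si](c2ccccc2)(c2ccccc2)C(C)(C)C)CC/C=C(/CO[Si](c2ccccc2)(c2ccccc2)C(C)(C)C)C[C@@H](OCc2ccc(OC)cc2)[C@H]1C(=C)CO[Si](C)(C)C(C)(C)C
F5 | step 21 | (6R)-4-nitrobenzoate of 29 | [O-][N+](=O)c1ccc(cc1)C(=O)O[C@@H]2/C=C(/CO[Si](c3ccccc3)(c3ccccc3)C(C)(C)C)CC/C=C(/CO[Si](c3ccccc3)(c3ccccc3)C(C)(C)C)C[C@@H](OCc3ccc(OC)cc3)[C@H]2C(=C)CO[Si](C)(C)C(C)(C)C
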